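Don't rank these set-ups by mixing first: amber holds its charge 250 s on average, the others 50 s.

| flask | starting material | capture agent | remark | time |
|---|---|---|---|---|
| amber | 0.50 mM | 0.0100 mM | a single well-mixed tank run continuously and read at steady state, 250 s in it on average |  |
| red | 0.50 mM | 0.0100 mM | everything together in a closed stirred flask, run for 50 s | 50 s |
| grey | 0.50 mM | 0.0100 mM | one stirred flow tank at steady state, fed with the mixture as stated, mean residence time 50 s |  |
| ochre | 0.50 mM | 0.0100 mM | a tube with plug flow, the mixed feed as stated, residence time 50 s | 50 s |

    2 starting material → homo dimer (k1 = 31.3 M⁻¹ s⁻¹)
    intermediate A ⇌ intermediate C (K2 = 0.109, k2 = 0.0514 s⁻¹)
    starting material → intermediate A (k3 = 0.201 s⁻¹)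
    intermediate A → side product (k4 = 0.00921 s⁻¹)
    intermediate A → intermediate B (k5 = 0.0495 s⁻¹)
    intermediate B → target (k6 = 0.0220 s⁻¹)
    capture agent + intermediate A → trapped intermediate (k7 = 24.7 M⁻¹ s⁻¹)

- the set-up with the highest amount of target at the outlet or at the end, in percent of the starting material put in ("none" if the first two lie within 2 percentage points) (amber / red / grey / ochre / none)
- amount of target at the outlet or at the end, in percent of the starting material put in, amber
- amount of target at the outlet or at the end, in percent of the starting material put in, red
- amount of target at the outlet or at the end, in percent of the starting material put in, grey
- amount of target at the outlet or at the end, in percent of the starting material put in, ochre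

- a species is counted by the starting material in it: one homo dimer counts as two
- for a step with 2 of a species take k times the square, and two of it per event
- the stated concentrations are those of everything mixed, before any reaction; amounts are the same in each set-up
- run time (red): 50 s

Set the zero of the scale before touching the clock. Define the branch share as the constant of the step to intermediate B divided by the sum of the two constants that lead from intermediate A to intermediate B and to side product: 84.3%. With endless time, and without homo dimer, capture or intermediate C, that is the target's ceiling. Capture at charged [capture agent] takes hardly any of intermediate A.

Now add the clock. In a stirred tank, a first-order stage passes the product of constant and residence time, over one plus that product. Take amber in two extreme versions. If the step to target, which has the smallest constant of the three stages, is the sole clock, it passes 84.6%, and the yield is 71.3%. If every stage is as slow as that one, the yield is 51.0%. The real tank lies between, since the two earlier stages are faster than the last but not instant. Multiply the stages: 65.5% for amber. The same product gives 30.0% for grey. A slice of ochre's tube is a closed flask, so ochre and red share one number. With the last step as sole clock that number is 56.2%, less than amber's 65.5%. Commit to amber.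

The forecast also names amber, with 64.6% for amber, 33.8% for red, 28.7% for grey and 33.8% for ochre, holding that the longer stay “far outweighs the back-mixing penalty”.

The simulation gives amber first: 64.6% for amber, 33.7% for red, 28.7% for grey, 33.7% for ochre. In red, starting material went with a half-life of 3.4 s by its first step alone, and at 50 s the flask still held 7.92% intermediate A and 36.9% intermediate B beside its target. Apply the branch share to grey: intermediate B plus target, over those two plus side product, reads 84.3%, with 84.3% reckoned. In amber, 14.2% side product multiplied by the share over one minus the share gives 76.2% sent towards intermediate B, and 64.6% of the charge stood as target.

(Its constants are assumed.)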